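**Assumptions.** Locants C1–C18 are those of the target chain (C1 = ester carbon, C6 and C14 = the two C–OO carbons, C18 = CMe2). CIP letters of some intermediates differ from the target only because substituent priorities change, and the SMILES give the geometry. (R)-Linalool of high ee and the (R)-hydroxyphosphonium salt of step 10 are taken as commercial. The route is a design resting on literature precedent; it has not been run.

**Retrosynthetic overview**
1. Target ⇐ C14 hydroperoxide masked as a 2-methoxyprop-2-yl peroxyketal; the saturated C8–C9 and C11–C12 links ⇐ Wittig and Julia–Kocienski olefinations followed by diimide, which leaves O–O bonds intact.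
2. C10 ⇐ a Roche-ester-derived (R)-(3-hydroxy-2-methylpropyl)phosphonium salt placed between two β-peroxy aldehydes.
3. Both tertiary C–OO centres (C6 and C14) ⇐ one 2,2-disubstituted oxetane from (R)-linalool, opened by H2O2 with inversion.
4. The 1,2-dioxane, the only ring of the target, is closed after the oxetane has been made and opened: 6-exo-tet SN2 of C6–OOH on a C3 mesylate (inversion). C2/C3 ⇐ Brown anti-crotylation; vinyl ⇒ CO2Me by ozonolysis.

**Step 1**
Reactants: 1 (R)-(−)-linalool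
Product: 3 (3R)-3,7-dimethyloct-6-ene-1,3-diol, via organoborane 2 (not isolated)
Conditions: 9-BBN, THF, 0 °C → rt; then NaOH, 30% H2O2, 0 °C
Reagents that add atoms: hydrogen peroxide, OO
Why: Hydroboration–oxidation; 9-BBN adds anti-Markovnikov to the vinyl group far faster than to the trisubstituted alkene, and the carbinol stereocentre is not touched.

**Step 2**
Reactants: 3 (3R)-3,7-dimethyloct-6-ene-1,3-diol
Product: 5 (2R)-2-methyl-2-(4-methylpent-3-en-1-yl)oxetane, via monotosylate 4 (not isolated)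
Conditions: n-BuLi (1 equiv), THF, 0 °C; TsCl (1 equiv); then n-BuLi (1 equiv), 0 → 60 °C
Reagents that add atoms: none
Why: One-pot primary sulfonylation and 4-exo-tet Williamson closure by the tertiary alkoxide; the C–O bond at the stereocentre is never broken, so configuration is retained.

**Step 3**
Reactants: 5 (2R)-2-methyl-2-(4-methylpent-3-en-1-yl)oxetane
Product: 6 3-[(2R)-2-methyloxetan-2-yl]propanal
Conditions: O3/O2, pyridine (3 equiv), CH2Cl2, −78 °C
Reagents that add atoms: ozone, [O-][O+]=O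
Why: Pyridine-mediated reductive ozonolysis cleaves the only alkene straight to the aldehyde, and the oxetane is inert to ozone at −78 °C.

**Step 4**
Reactants: 6 3-[(2R)-2-methyloxetan-2-yl]propanal
Product: 8 (3S,4R)-3-methyl-6-[(2R)-2-methyloxetan-2-yl]hex-1-en-4-ol, via borinate ester 7 (not isolated)
Conditions: trans-2-butene, n-BuLi, KOt-Bu, THF, −78 → −45 °C; (−)-Ipc2BOMe, −78 °C; BF3·OEt2 (1.0 equiv); 6, −78 °C; then NaOH, H2O2, rt
Reagents that add atoms: trans-2-butene, C/C=C/C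
Why: Brown asymmetric crotylboration; the (E)-crotylborane reacts through a chair transition state to give the anti product, and the (+)-α-pinene-derived Ipc groups direct si-face attack, setting C2 (final) and C3 (OH to be inverted) under reagent control.

**Step 5**
Reactants: 8 (3S,4R)-3-methyl-6-[(2R)-2-methyloxetan-2-yl]hex-1-en-4-ol
Product: 9 (3S,4R)-3-methyl-6-[(2R)-2-methyloxetan-2-yl]hex-1-en-4-yl methanesulfonate
Conditions: MsCl, Et3N, CH2Cl2, 0 °C
Reagents that add atoms: methanesulfonyl chloride, CS(=O)(=O)Cl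
Why: O-Sulfonylation of the secondary alcohol with retention, making C3 a leaving-group carbon while the oxetane stays intact.

**Step 6**
Reactants: 9 (3S,4R)-3-methyl-6-[(2R)-2-methyloxetan-2-yl]hex-1-en-4-yl methanesulfonate
Product: 10 (3S,4R,7S)-7-hydroperoxy-9-hydroxy-3,7-dimethylnon-1-en-4-yl methanesulfonate
Conditions: anhydrous H2O2 in Et2O (10 equiv), TMSOTf (0.2 equiv), −78 → 0 °C
Reagents that add atoms: hydrogen peroxide, OO
Why: Lewis-acid-promoted perhydrolysis of the oxetane; H2O2 attacks the tertiary carbon with inversion, which converts the linalool centre into the C6 configuration and frees the C8 alcohol.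

**Step 7**
Reactants: 10 (3S,4R,7S)-7-hydroperoxy-9-hydroxy-3,7-dimethylnon-1-en-4-yl methanesulfonate
Product: 11 2-[(3S,6S)-6-[(2S)-but-3-en-2-yl]-3-methyl-1,2-dioxan-3-yl]ethan-1-ol
Conditions: KOt-Bu (1.05 equiv), 18-crown-6, THF, 0 °C
Reagents that add atoms: none
Why: Intramolecular hydroperoxide alkylation; the peroxy anion (formed in preference to the alkoxide) displaces the mesylate by 6-exo-tet SN2 with inversion, setting C3 and closing the 1,2-dioxane.

**Step 8**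
Reactants: 11 2-[(3S,6S)-6-[(2S)-but-3-en-2-yl]-3-methyl-1,2-dioxan-3-yl]ethan-1-ol
Product: 12 methyl (2R)-2-[(3S,6S)-6-(2-hydroxyethyl)-6-methyl-1,2-dioxan-3-yl]propanoate
Conditions: O3/O2, 2.5 M NaOH in MeOH (5 equiv), CH2Cl2, −78 °C
Reagents that add atoms: ozone, [O-][O+]=O; methanol, CO
Why: Marshall ozonolysis in methanolic NaOH turns the terminal alkene directly into the methyl ester, and at −78 °C neither C2 is enolised nor the peroxide cleaved.

**Step 9**
Reactants: 12 methyl (2R)-2-[(3S,6S)-6-(2-hydroxyethyl)-6-methyl-1,2-dioxan-3-yl]propanoate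
Product: 13 methyl (2R)-2-[(3S,6S)-6-methyl-6-(2-oxoethyl)-1,2-dioxan-3-yl]propanoate
Conditions: TEMPO (10 mol%), PhI(OAc)2, CH2Cl2, rt
Reagents that add atoms: none
Why: Oxoammonium (TEMPO/BAIB) oxidation stops at the aldehyde and is neutral enough for the dioxane and the ester.

**Step 10**
Reactants: 13 methyl (2R)-2-[(3S,6S)-6-methyl-6-(2-oxoethyl)-1,2-dioxan-3-yl]propanoate; 14 (R)-(3-hydroxy-2-methylpropyl)triphenylphosphonium bromide
Product: 15 methyl (2R)-2-[(3S,6S)-6-[(2Z,4S)-5-hydroxy-4-methylpent-2-en-1-yl]-6-methyl-1,2-dioxan-3-yl]propanoate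
Conditions: 14, NaHMDS (2 equiv per 14), THF, 0 °C; then 13, −78 °C → rt
Reagents that add atoms: none
Why: Wittig olefination with the alkoxide ylide forms C8=C9 (Z) at −78 °C faster than any enolisation, and brings in C10 with its configuration from the chiral pool.

**Step 11**
Reactants: 15 methyl (2R)-2-[(3S,6S)-6-[(2Z,4S)-5-hydroxy-4-methylpent-2-en-1-yl]-6-methyl-1,2-dioxan-3-yl]propanoate
Product: 16 methyl (2R)-2-[(3S,6S)-6-methyl-6-[(2Z,4S)-4-methyl-5-[(1-phenyl-1H-tetrazol-5-yl)sulfanyl]pent-2-en-1-yl]-1,2-dioxan-3-yl]propanoate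
Conditions: 1-phenyl-1H-tetrazole-5-thiol, PPh3, DIAD, THF, 0 °C → rt
Reagents that add atoms: 1-phenyl-1H-tetrazole-5-thiol, Sc1nnnn1-c1ccccc1
Why: Mitsunobu thioetherification of the primary alcohol; PPh3 is consumed by DIAD at 0 °C before it can attack the hindered dialkyl peroxide, and no stereocentre is involved.

**Step 12**
Reactants: 16 methyl (2R)-2-[(3S,6S)-6-methyl-6-[(2Z,4S)-4-methyl-5-[(1-phenyl-1H-tetrazol-5-yl)sulfanyl]pent-2-en-1-yl]-1,2-dioxan-3-yl]propanoate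
Product: 17 methyl (2R)-2-[(3S,6S)-6-methyl-6-[(2Z,4S)-4-methyl-5-[(1-phenyl-1H-tetrazol-5-yl)sulfonyl]pent-2-en-1-yl]-1,2-dioxan-3-yl]propanoate
Conditions: (NH4)6Mo7O24·4H2O (10 mol%), 30% H2O2, EtOH, 0 °C → rt
Reagents that add atoms: hydrogen peroxide, OO
Why: Molybdate-catalysed sulfide-to-sulfone oxidation is chemoselective over the unactivated 1,2-disubstituted alkene and harmless to the dioxane.

**Step 13**
Reactants: 5 (2R)-2-methyl-2-(4-methylpent-3-en-1-yl)oxetane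
Product: 18 (3S)-3-hydroperoxy-3,7-dimethyloct-6-en-1-ol
Conditions: anhydrous H2O2 in Et2O (10 equiv), TMSOTf (0.2 equiv), −78 → 0 °C
Reagents that add atoms: hydrogen peroxide, OO
Why: The same oxetane perhydrolysis with inversion at the tertiary carbon sets the C14 configuration; the alkene cannot usefully trap the developing cation (four-ring or anti-Markovnikov closure only).

**Step 14**
Reactants: 18 (3S)-3-hydroperoxy-3,7-dimethyloct-6-en-1-ol
Product: 20 (3S)-3-[(2-methoxypropan-2-yl)peroxy]-3,7-dimethyloct-6-en-1-ol, via bis-ketal 19 (not isolated)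
Conditions: 2-methoxypropene (3 equiv), PPTS (5 mol%), CH2Cl2, 0 °C; then MeOH, 0 °C, 10 min; Et3N
Reagents that add atoms: 2-methoxypropene, COC(C)=C
Why: Acid-catalysed ketalisation protects OOH and OH, and the much more labile alkyl mixed ketal is then methanolysed selectively, leaving the peroxyketal.

**Step 15**
Reactants: 20 (3S)-3-[(2-methoxypropan-2-yl)peroxy]-3,7-dimethyloct-6-en-1-ol
Product: 21 (3S)-3-[(2-methoxypropan-2-yl)peroxy]-3,7-dimethyloct-6-enal
Conditions: Dess–Martin periodinane, pyridine, CH2Cl2, 0 °C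
Reagents that add atoms: none
Why: Buffered Dess–Martin oxidation gives the β-peroxy aldehyde without acid (peroxyketal) or strong base (β-elimination).

**Step 16**
Reactants: 17 methyl (2R)-2-[(3S,6S)-6-methyl-6-[(2Z,4S)-4-methyl-5-[(1-phenyl-1H-tetrazol-5-yl)sulfonyl]pent-2-en-1-yl]-1,2-dioxan-3-yl]propanoate; 21 (3S)-3-[(2-methoxypropan-2-yl)peroxy]-3,7-dimethyloct-6-enal
Product: 22 methyl (2R)-2-[(3S,6S)-6-[(2Z,4S,5E,8S)-8-[(2-methoxypropan-2-yl)peroxy]-4,8,12-trimethyltrideca-2,5,11-trien-1-yl]-6-methyl-1,2-dioxan-3-yl]propanoate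
Conditions: 17, KHMDS, DME, −60 °C; then 21, −60 °C → rt
Reagents that add atoms: none
Why: Julia–Kocienski olefination joins C11 to C12; the sulfone CH2 is far more acidic than the ester α-CH, and the alkene geometry (E major) is irrelevant because it is reduced next.

**Step 17**
Reactants: 22 methyl (2R)-2-[(3S,6S)-6-[(2Z,4S,5E,8S)-8-[(2-methoxypropan-2-yl)peroxy]-4,8,12-trimethyltrideca-2,5,11-trien-1-yl]-6-methyl-1,2-dioxan-3-yl]propanoate
Product: 23 methyl (2R)-2-[(3S,6R)-6-[(4S,8R)-8-[(2-methoxypropan-2-yl)peroxy]-4,8,12-trimethyltridec-11-en-1-yl]-6-methyl-1,2-dioxan-3-yl]propanoate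
Conditions: 2-nitrobenzenesulfonyl hydrazide (portionwise, monitored), Et3N, CH2Cl2, rt; AgNO3–SiO2 chromatography
Reagents that add atoms: none
Why: Diimide reduction delivers H2 to C=C but not to O–O, and 1,2-disubstituted alkenes react roughly ten times faster than the trisubstituted C17=C18, so the reaction is stopped at the optimum and over- and under-reduced material is removed by argentation chromatography.

**Step 18**
Reactants: 23 methyl (2R)-2-[(3S,6R)-6-[(4S,8R)-8-[(2-methoxypropan-2-yl)peroxy]-4,8,12-trimethyltridec-11-en-1-yl]-6-methyl-1,2-dioxan-3-yl]propanoate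
Product: 24 methyl (2R)-2-[(3S,6R)-6-[(4R,8R)-8-hydroperoxy-4,8,12-trimethyltridec-11-en-1-yl]-6-methyl-1,2-dioxan-3-yl]propanoate (target)
Conditions: AcOH/THF/H2O (4:2:1), rt
Reagents that add atoms: none
Why: Mild acid hydrolysis of the peroxyketal frees the tertiary hydroperoxide without touching the dioxane, ester, alkene or any stereocentre.

**Compound list**
1 | (R)-(−)-linalool, (3R)-3,7-dimethylocta-1,6-dien-3-ol | C=C[C@](C)(O)CCC=C(C)C | starting material
2 | 9-[(3S)-3-hydroxy-3,7-dimethyloct-6-en-1-yl]-9-borabicyclo[3.3.1]nonane | CC(C)=CCC[C@@](C)(O)CCB1C2CCCC1CCC2 | intermediate (not isolated)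
3 | (3R)-3,7-dimethyloct-6-ene-1,3-diol | OCC[C@](C)(O)CCC=C(C)C | intermediate
4 | (3R)-3-hydroxy-3,7-dimethyloct-6-en-1-yl 4-methylbenzenesulfonate | Cc1ccc(cc1)S(=O)(=O)OCC[C@](C)(O)CCC=C(C)C | intermediate (not isolated)
5 | (2R)-2-methyl-2-(4-methylpent-3-en-1-yl)oxetane | C[C@@]1(CCC=C(C)C)CCO1 | intermediate
6 | 3-[(2R)-2-methyloxetan-2-yl]propanal | C[C@@]1(CCC=O)CCO1 | intermediate
7 | O-diisopinocampheylboryl ether of 8 (Ipc from (+)-α-pinene) | C=C[C@H](C)[C@@H](CC[C@]1(C)CCO1)OB([C@@H]1C[C@@H]2C[C@H]([C@H]1C)C2(C)C)[C@@H]1C[C@@H]2C[C@H]([C@H]1C)C2(C)C | intermediate (not isolated)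
8 | (3S,4R)-3-methyl-6-[(2R)-2-methyloxetan-2-yl]hex-1-en-4-ol | C=C[C@H](C)[C@H](O)CC[C@]1(C)CCO1 | intermediate
9 | (3S,4R)-3-methyl-6-[(2R)-2-methyloxetan-2-yl]hex-1-en-4-yl methanesulfonate | C=C[C@H](C)[C@H](OS(C)(=O)=O)CC[C@]1(C)CCO1 | intermediate
10 | (3S,4R,7S)-7-hydroperoxy-9-hydroxy-3,7-dimethylnon-1-en-4-yl methanesulfonate | C=C[C@H](C)[C@H](OS(C)(=O)=O)CC[C@@](C)(CCO)OO | intermediate
11 | 2-[(3S,6S)-6-[(2S)-but-3-en-2-yl]-3-methyl-1,2-dioxan-3-yl]ethan-1-ol | C=C[C@H](C)[C@@H]1CC[C@@](C)(CCO)OO1 | intermediate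
12 | methyl (2R)-2-[(3S,6S)-6-(2-hydroxyethyl)-6-methyl-1,2-dioxan-3-yl]propanoate | COC(=O)[C@H](C)[C@@H]1CC[C@@](C)(CCO)OO1 | intermediate
13 | methyl (2R)-2-[(3S,6S)-6-methyl-6-(2-oxoethyl)-1,2-dioxan-3-yl]propanoate | COC(=O)[C@H](C)[C@@H]1CC[C@@](C)(CC=O)OO1 | intermediate
14 | (R)-(3-hydroxy-2-methylpropyl)triphenylphosphonium bromide | OC[C@@H](C)C[P+](c1ccccc1)(c1ccccc1)c1ccccc1.[Br-] | starting material
15 | methyl (2R)-2-[(3S,6S)-6-[(2Z,4S)-5-hydroxy-4-methylpent-2-en-1-yl]-6-methyl-1,2-dioxan-3-yl]propanoate | COC(=O)[C@H](C)[C@@H]1CC[C@@](C)(C/C=C\[C@H](C)CO)OO1 | intermediate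
16 | methyl (2R)-2-[(3S,6S)-6-methyl-6-[(2Z,4S)-4-methyl-5-[(1-phenyl-1H-tetrazol-5-yl)sulfanyl]pent-2-en-1-yl]-1,2-dioxan-3-yl]propanoate | COC(=O)[C@H](C)[C@@H]1CC[C@@](C)(C/C=C\[C@H](C)CSc2nnnn2-c2ccccc2)OO1 | intermediate
17 | methyl (2R)-2-[(3S,6S)-6-methyl-6-[(2Z,4S)-4-methyl-5-[(1-phenyl-1H-tetrazol-5-yl)sulfonyl]pent-2-en-1-yl]-1,2-dioxan-3-yl]propanoate | COC(=O)[C@H](C)[C@@H]1CC[C@@](C)(C/C=C\[C@H](C)CS(=O)(=O)c2nnnn2-c2ccccc2)OO1 | intermediate
18 | (3S)-3-hydroperoxy-3,7-dimethyloct-6-en-1-ol | OCC[C@](C)(CCC=C(C)C)OO | intermediate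
19 | (3S)-1-[(2-methoxypropan-2-yl)oxy]-3-[(2-methoxypropan-2-yl)peroxy]-3,7-dimethyloct-6-ene | COC(C)(C)OCC[C@](C)(CCC=C(C)C)OOC(C)(C)OC | intermediate (not isolated)
20 | (3S)-3-[(2-methoxypropan-2-yl)peroxy]-3,7-dimethyloct-6-en-1-ol | OCC[C@](C)(CCC=C(C)C)OOC(C)(C)OC | intermediate
21 | (3S)-3-[(2-methoxypropan-2-yl)peroxy]-3,7-dimethyloct-6-enal | O=CC[C@](C)(CCC=C(C)C)OOC(C)(C)OC | intermediate
22 | methyl (2R)-2-[(3S,6S)-6-[(2Z,4S,5E,8S)-8-[(2-methoxypropan-2-yl)peroxy]-4,8,12-trimethyltrideca-2,5,11-trien-1-yl]-6-methyl-1,2-dioxan-3-yl]propanoate | COC(=O)[C@H](C)[C@@H]1CC[C@@](C)(C/C=C\[C@H](C)/C=C/C[C@](C)(CCC=C(C)C)OOC(C)(C)OC)OO1 | intermediate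
23 | methyl (2R)-2-[(3S,6R)-6-[(4S,8R)-8-[(2-methoxypropan-2-yl)peroxy]-4,8,12-trimethyltridec-11-en-1-yl]-6-methyl-1,2-dioxan-3-yl]propanoate | COC(=O)[C@H](C)[C@@H]1CC[C@@](C)(CCC[C@H](C)CCC[C@](C)(CCC=C(C)C)OOC(C)(C)OC)OO1 | intermediate
24 | methyl (2R)-2-[(3S,6R)-6-[(4R,8R)-8-hydroperoxy-4,8,12-trimethyltridec-11-en-1-yl]-6-methyl-1,2-dioxan-3-yl]propanoate | COC(=O)[C@H](C)[C@@H]1CC[C@@](C)(CCC[C@H](C)CCC[C@](C)(CCC=C(C)C)OO)OO1 | target

**Total step count:** 18. **Longest linear sequence:** 15 (steps 1–12, then 16–18); the other branch is steps 1, 2, 13–15.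

**Three steps most likely to fail**

Step 7. The SN2 centre is secondary and flanked by an allylic methine, so E2 to a diene can compete. The fallback sets out from 6 and comes back at 12. Aldehyde 6 is olefinated with methyl 2-(triphenylphosphoranylidene)propanoate (CH2Cl2, rt) to methyl (2E)-2-methyl-5-[(2R)-2-methyloxetan-2-yl]pent-2-enoate F1. The oxetane is opened with H2O2/TMSOTf as in step 6 to methyl (2E,6S)-6-hydroperoxy-8-hydroxy-2,6-dimethyloct-2-enoate F2. F2 is then closed by a 6-exo-trig oxa-Michael addition (Et2NH, CF3CH2OH) to give 12 together with its C2/C3 diastereomers, which are removed by HPLC. This replaces steps 4–8 by a ring closure that cannot eliminate, at the price of stereocontrol at C2 and C3.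

Step 8. Methanolic NaOH meets a peroxide with an α-hydrogen and a transient β-peroxy aldehyde, so Kornblum–DeLaMare cleavage, retro-Michael opening or C2 epimerisation are possible. The fallback sets out from 11 and comes back at 12. Neutral ozonolysis (O3, pyridine, CH2Cl2, −78 °C) gives (2R)-2-[(3S,6S)-6-(2-hydroxyethyl)-6-methyl-1,2-dioxan-3-yl]propanal F3. Pinnick oxidation (NaClO2, NaH2PO4, 2-methyl-2-butene, t-BuOH/H2O) gives (2R)-2-[(3S,6S)-6-(2-hydroxyethyl)-6-methyl-1,2-dioxan-3-yl]propanoic acid F4. TMSCHN2 in MeOH/toluene then gives 12.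

Step 17. Diimide discriminates only moderately between the two 1,2-disubstituted alkenes and the prenyl-type alkene, so some over-reduction is expected. The fallback sets out from 6 (with 17 as coupling partner) and comes back at 23; it installs C17=C18 only after the reduction.
- Aldehyde 6 is reduced (NaBH4, MeOH) to 3-[(2R)-2-methyloxetan-2-yl]propan-1-ol F5 and silylated (TBDPSCl, imidazole) to tert-butyl{3-[(2R)-2-methyloxetan-2-yl]propoxy}diphenylsilane F6.
- Perhydrolysis as in step 13 gives (3S)-6-[(tert-butyldiphenylsilyl)oxy]-3-hydroperoxy-3-methylhexan-1-ol F7.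
- Ketalisation as in step 14 passes through (3S)-6-[(tert-butyldiphenylsilyl)oxy]-1-[(2-methoxypropan-2-yl)oxy]-3-[(2-methoxypropan-2-yl)peroxy]-3-methylhexane F8 to (3S)-6-[(tert-butyldiphenylsilyl)oxy]-3-[(2-methoxypropan-2-yl)peroxy]-3-methylhexan-1-ol F9.
- Dess–Martin oxidation with pyridine gives (3S)-6-[(tert-butyldiphenylsilyl)oxy]-3-[(2-methoxypropan-2-yl)peroxy]-3-methylhexanal F10.
- Julia–Kocienski coupling with 17 (KHMDS, DME) gives methyl (2R)-2-[(3S,6S)-6-[(2Z,4S,5E,8S)-11-[(tert-butyldiphenylsilyl)oxy]-8-[(2-methoxypropan-2-yl)peroxy]-4,8-dimethylundeca-2,5-dien-1-yl]-6-methyl-1,2-dioxan-3-yl]propanoate F11.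
- F11 has no other alkene, so diimide is run to completion to methyl (2R)-2-[(3S,6R)-6-[(4S,8R)-11-[(tert-butyldiphenylsilyl)oxy]-8-[(2-methoxypropan-2-yl)peroxy]-4,8-dimethylundecyl]-6-methyl-1,2-dioxan-3-yl]propanoate F12.
- TBAF gives methyl (2R)-2-[(3S,6R)-6-[(4S,8R)-11-hydroxy-8-[(2-methoxypropan-2-yl)peroxy]-4,8-dimethylundecyl]-6-methyl-1,2-dioxan-3-yl]propanoate F13.
- Dess–Martin oxidation with pyridine gives methyl (2R)-2-[(3S,6R)-6-[(4S,8R)-8-[(2-methoxypropan-2-yl)peroxy]-4,8-dimethyl-11-oxoundecyl]-6-methyl-1,2-dioxan-3-yl]propanoate F14.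
- Wittig olefination with isopropylidenetriphenylphosphorane (THF, −78 °C) gives 23.

**Further compounds**
F1 | step 7 | methyl (2E)-2-methyl-5-[(2R)-2-methyloxetan-2-yl]pent-2-enoate | COC(=O)/C(C)=C/CC[C@]1(C)CCO1
F2 | step 7 | methyl (2E,6S)-6-hydroperoxy-8-hydroxy-2,6-dimethyloct-2-enoate | COC(=O)/C(C)=C/CC[C@@](C)(CCO)OO
F3 | step 8 | (2R)-2-[(3S,6S)-6-(2-hydroxyethyl)-6-methyl-1,2-dioxan-3-yl]propanal | O=C[C@H](C)[C@@H]1CC[C@@](C)(CCO)OO1
F4 | step 8 | (2R)-2-[(3S,6S)-6-(2-hydroxyethyl)-6-methyl-1,2-dioxan-3-yl]propanoic acid | OC(=O)[C@H](C)[C@@H]1CC[C@@](C)(CCO)OO1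
F5 | step 17 | 3-[(2R)-2-methyloxetan-2-yl]propan-1-ol | C[C@@]1(CCCO)CCO1
F6 | step 17 | tert-butyl{3-[(2R)-2-methyloxetan-2-yl]propoxy}diphenylsilane | C[C@@]1(CCCO[Si](c2ccccc2)(c2ccccc2)C(C)(C)C)CCO1
F7 | step 17 | (3S)-6-[(tert-butyldiphenylsilyl)oxy]-3-hydroperoxy-3-methylhexan-1-ol | OCC[C@](C)(CCCO[Si](c1ccccc1)(c1ccccc1)C(C)(C)C)OO
F8 | step 17 | (3S)-6-[(tert-butyldiphenylsilyl)oxy]-1-[(2-methoxypropan-2-yl)oxy]-3-[(2-methoxypropan-2-yl)peroxy]-3-methylhexane | COC(C)(C)OCC[C@](C)(CCCO[Si](c1ccccc1)(c1ccccc1)C(C)(C)C)OOC(C)(C)OC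
F9 | step 17 | (3S)-6-[(tert-butyldiphenylsilyl)oxy]-3-[(2-methoxypropan-2-yl)peroxy]-3-methylhexan-1-ol | OCC[C@](C)(CCCO[Si](c1ccccc1)(c1ccccc1)C(C)(C)C)OOC(C)(C)OC
F10 | step 17 | (3S)-6-[(tert-butyldiphenylsilyl)oxy]-3-[(2-methoxypropan-2-yl)peroxy]-3-methylhexanal | O=CC[C@](C)(CCCO[Si](c1ccccc1)(c1ccccc1)C(C)(C)C)OOC(C)(C)OC
F11 | step 17 | methyl (2R)-2-[(3S,6S)-6-[(2Z,4S,5E,8S)-11-[(tert-butyldiphenylsilyl)oxy]-8-[(2-methoxypropan-2-yl)peroxy]-4,8-dimethylundeca-2,5-dien-1-yl]-6-methyl-1,2-dioxan-3-yl]propanoate | COC(=O)[C@H](C)[C@@H]1CC[C@@](C)(C/C=C\[C@H](C)/C=C/C[C@](C)(CCCO[Si](c2ccccc2)(c2ccccc2)C(C)(C)C)OOC(C)(C)OC)OO1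
F12 | step 17 | methyl (2R)-2-[(3S,6R)-6-[(4S,8R)-11-[(tert-butyldiphenylsilyl)oxy]-8-[(2-methoxypropan-2-yl)peroxy]-4,8-dimethylundecyl]-6-methyl-1,2-dioxan-3-yl]propanoate | COC(=O)[C@H](C)[C@@H]1CC[C@@](C)(CCC[C@H](C)CCC[C@](C)(CCCO[Si](c2ccccc2)(c2ccccc2)C(C)(C)C)OOC(C)(C)OC)OO1
F13 | step 17 | methyl (2R)-2-[(3S,6R)-6-[(4S,8R)-11-hydroxy-8-[(2-methoxypropan-2-yl)peroxy]-4,8-dimethylundecyl]-6-methyl-1,2-dioxan-3-yl]propanoate | COC(=O)[C@H](C)[C@@H]1CC[C@@](C)(CCC[C@H](C)CCC[C@](C)(CCCO)OOC(C)(C)OC)OO1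
F14 | step 17 | methyl (2R)-2-[(3S,6R)-6-[(4S,8R)-8-[(2-methoxypropan-2-yl)peroxy]-4,8-dimethyl-11-oxoundecyl]-6-methyl-1,2-dioxan-3-yl]propanoate | COC(=O)[C@H](C)[C@@H]1CC[C@@](C)(CCC[C@H](C)CCC[C@](C)(CCC=O)OOC(C)(C)OC)OO1
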